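## Structural features

The target is a 2-O-alkylglycerol: an unbranched eight-carbon chain joins the secondary oxygen of glycerol to a tetracyclo[6.4.0.0(2,7).0(3,6)]dodecane, that is, a cyclohexane (ring A) fused in a straight line to three cyclobutanes (rings B, C and D). Six contiguous methine stereocentres make up the A/B, B/C and C/D fusion bonds; every fusion is cis and neighbouring rings lie on opposite faces of the ring between them, so the ladder is the cis,anti,cis,anti,cis isomer. The seventh stereocentre is the chain-bearing carbon of ring A, one CH2 away from one A/B fusion carbon and two CH2 groups away from the other; it is S, its chain stands cis to ring B, and it alone makes the otherwise meso core chiral. The fragile parts are the two overlapping bicyclo[2.2.0]hexane units, whose central σ bonds are open to thermal, electrophilic, transition-metal and hydrogenolytic cleavage, and every cyclobutene and bicyclo[2.1.0]pentane intermediate on the way; the 1,3-diol only needs masking. The real difficulty is twofold: three strained rings must be fused with full control of the fusion geometry, and the remote stereocentre on ring A must be related to the ladder in the relative and the absolute sense although no functional group links them in the target. The key step exploits the fact that ring C consists of the two outer CH carbons of ring B plus two further carbons and is therefore the one-carbon homologue of a cyclopropane fused to that outer CH–CH bond: a carbene centre on the apex of this cyclopropane accepts one of the two cyclopropane bonds running to ring B and turns the three-membered ring into the cyclobutene of ring C.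

## Logic of the disconnections

**34 to 33.** The two O–H bonds of the diol are traced back to the two acetal C–O bonds of 33. A free 1,3-diol would interfere with bases, hydrides and carbenoids, whereas the six-membered acetal is inert to all of them and falls to dilute acid that leaves cyclobutanes untouched. Nothing is gained in the skeleton; the demand is that the last step needs only mild aqueous acid.

**33 to 32.** Two C–H bonds on the CH2–CH2 edge of ring D are removed, giving the ring D double bond of 32. A cyclobutene is what the ring expansion delivers, so no extra functional group is needed. The forward step must add hydrogen without a metal surface that could hydrogenolyse the ladder.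

**32 to 29, 27, then 26 and 20.** In 32 the bond between one C/D fusion carbon and the adjacent sp2 carbon of ring D is cut, which contracts ring D to a cyclopropane on the outer edge of ring C with an exocyclic carbene carbon, stored as 29. 29 goes back to 27 by functional-group change, and the two cyclopropane bonds of 27 are cut to give 26 and 20. Ring D is thereby reduced to a two-carbon reagent. The forward steps must cyclopropanate on the exo face and must run the expansion in the presence of an existing bicyclo[2.2.0]hexane.

**26 to 23 (key disconnection).** The same cut is made one ring earlier: the bond between one outer CH of ring B and an sp2 carbon of ring C is broken, giving the cyclopropane-fused 23. The cut creates no stereocentre and needs no second component, and either of the two equivalent bonds can be chosen. Ring C disappears, leaving a bicyclo[2.1.0]pentane that comes from an alkene. The forward 1,2-shift must outrun fragmentation and must run cold enough to spare the strained σ bonds.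

**23 to 21, then 19 and 20.** After functional-group change to 21, the two bonds from the cyclopropane apex to the outer carbons of ring B are cut. This leaves the chain-bearing bicyclic alkene 19 and the reagent 20. The forward addition must come from the face of ring B anti to ring A, which is the convex face.

**19 to 16, then 14.** The bond between an A/B fusion carbon and an sp2 carbon of ring B is cut in the same way, leading through 16 to the cyclopropane ester 14. This is the least strained and best precedented member of the expansion series. The cyclopropane must sit cis to the chain on ring A, and an intermolecular cyclopropanation could not guarantee this.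

**14 to 9 and 12 (through 13).** The bond between the first and second chain carbons, counted from ring A, is cut so that the first carbon is the former carboxyl carbon of 1. The seven-carbon chain with the masked glycerol becomes a separate fragment. The forward sp3–sp3 coupling must tolerate a hindered ester and an acetal.

**12 to 10 and 11.** The ether C–O bond is cut. Both pieces are commercial; the forward alkylation must be stopped at mono-substitution of 11.

**9 to 8, 7, then 6.** After functional-group changes back to 7, a bond is formed in the retrosynthetic sense: the carboxyl carbon on ring A is joined to the cyclopropane apex, giving the bridged ketone 6. A one-carbon bridge can exist only if the carboxyl carbon and the cyclopropane are cis, so the relative configuration that was hard to control becomes a consequence of ring constraints. The forward C–C cleavage must occur on the cyclopropane side of the ketone and must leave the two carboxyl groups distinguishable.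

**6 to 5, 4, then 1 and 2.** The two bonds from the apex to the former alkene carbons are cut (5), the diazo group is removed (4), and the bond between the ketone carbon and the methylene is cut to 1 and 2. All stereochemistry now rests on the single stereocentre of 1, and 2 supplies the two outer carbons of ring B. The carbenoid must add to the alkene and not insert into C–H bonds, and the centre next to the carbonyl must not epimerise.

## Other disconnections considered

**Alternative 1:** The cut is the σ bond shared by rings B and C. In the forward sense the cyclohexadiene anhydride A1 (cis-1,2-dihydrophthalic anhydride) would undergo a disrotatory four-electron photo-electrocyclisation to the bicyclic anhydride A2.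

- In its favour: one photon would form ring B, ring C and the cis B/C fusion; the anhydride of A2 lies anti to the cyclobutene, which is the relation ring A needs; the ring C double bond is in place for ring D; no diazo compound or carbene is involved.
- Against it here: A1 is not an article of commerce and re-aromatises or isomerises easily. A2 is meso, so ring A would have to be annulated from two carboxyl carbons plus two further carbons, and the chain stereocentre would have to be set by an enantioselective desymmetrisation and a diastereoselective step. Ring D would still be missing.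
- Comparison: on the B/C stereochemistry and on mechanistic predictability this alternative is the equal of, or better than, the chosen plan (one pericyclic step against steps 10 to 13). On the step count for rings B and C it is better. On the relative and absolute configuration of the chain carbon it is worse, because the chosen plan takes both from 1 through the tether of step 3. The total count would probably not be lower.

**Alternative 2:** The cut removes the two ring A bonds that leave the A/B fusion carbons. In the forward sense the diene A4 (buta-1,3-diene) would add under high pressure to one cyclobutene of the tricyclic diene A3 (the anti dimer of cyclobutadiene), giving the meso tetracyclic diene A5.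

- In its favour: rings B, C and D arrive in A3 with the correct cis,anti,cis geometry, exo-face cycloaddition would give the cis A/B fusion anti to ring C, and all four rings exist after one step. This is the most convergent of the plans.
- Against it here: A3 is laborious to prepare and thermally labile; an unactivated dienophile needs forcing conditions; both cyclobutenes can react. A5 is meso with two double bonds, so the chain would have to be placed on the ring A alkene in the presence of the more reactive ring D alkene, at one of two enantiotopic carbons, and on the concave face (cis to ring B), whereas reagents prefer the convex face.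
- Comparison: on convergence and rings formed per step the alternative is better; on ladder stereochemistry it is equal. On chemoselectivity and on both aspects of the chain stereocentre it is worse than the chosen plan, which is longer but has each stereochemical issue answered by a substrate constraint.

**Alternative 3:** The cut removes both ring C bonds that link ring B to ring D. In the forward sense the cyclobutene of the bicyclic diene A6 (cis-bicyclo[4.2.0]octa-3,7-diene) and cyclobutene A7 would undergo a CuOTf-templated [2+2] photocycloaddition to the meso tetracyclic alkene A8.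

- In its favour: ring C is formed and ring D delivered in one step, the copper template selects strained alkenes and should give the cis,anti,cis product, and no diazo chemistry is needed.
- Against it here: cross-coupling of two similar cyclobutenes competes with both homodimerisations, so volatile A7 would be needed in large excess. A8 is meso, so the chain stereocentre problem of alternative 2 returns, although with one alkene only.
- Comparison: on step economy the alternative is clearly better than the chosen plan (rings C and D in one step against steps 11 to 17). On ladder stereochemistry it is equal, and a templated cycloaddition is at least as predictable as two carbene shifts. It is worse only at the remote stereocentre. The same cycloaddition run on 19, which already carries that stereocentre, would lead directly to 33; this hybrid is kept in reserve, its weak point being the statistical cross-coupling.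

Key step: step 13

Assumption (remark on the chemistry): each cyclopropane ester, aldehyde and tosylhydrazone is drawn and named as its exo epimer; any endo epimer formed alongside is carried forward, because both epimers give the same cyclobutene.

## Route

Step 1
Reactants: 1 (S)-cyclohex-3-ene-1-carboxylic acid; 2 mono-tert-butyl malonate
Product: 4 tert-butyl 3-[(1S)-cyclohex-3-en-1-yl]-3-oxopropanoate, via acyl imidazolide 3 (not isolated)
Conditions: CDI, THF, rt; then 2, MgCl2, Et3N, MeCN, rt → 40 °C; aq. citric acid
Reagents that add atoms: none
Why: Masamune–Brooks C-acylation: the acyl imidazolide acylates the magnesium enolate of the malonate half ester and the adduct loses CO2 on acidic work-up; the neutral activation and the chelated enolate should leave the stereocentre next to the carbonyl untouched, and no new stereocentre is formed.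

Step 2
Reactants: 4 tert-butyl 3-[(1S)-cyclohex-3-en-1-yl]-3-oxopropanoate
Product: 5 tert-butyl 2-diazo-3-[(1S)-cyclohex-3-en-1-yl]-3-oxopropanoate
Conditions: 4-acetamidobenzenesulfonyl azide, Et3N, MeCN, 0 °C → rt
Reagents that add atoms: 4-acetamidobenzenesulfonyl azide, CC(=O)Nc1ccc(cc1)S(=O)(=O)N=[N+]=[N-]
Why: Regitz diazo transfer to the doubly activated methylene; only that position is deprotonated by Et3N, so the ring stereocentre is not at risk, and the crystalline sulfonyl azide is chosen for safer handling.

Step 3
Reactants: 5 tert-butyl 2-diazo-3-[(1S)-cyclohex-3-en-1-yl]-3-oxopropanoate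
Product: 6 tert-butyl (5S)-8-oxotricyclo[3.2.1.0(2,7)]octane-1-carboxylate (cyclopropane and keto bridge on the same face of the six-membered ring)
Conditions: Cu(acac)2 (5 mol %), toluene, 90 °C, slow addition of 5
Reagents that add atoms: none
Why: Copper-carbenoid intramolecular cyclopropanation of an unsaturated α-diazo-β-keto ester, the ester-substituted version of the classical cyclisation of cyclohex-3-enyl diazomethyl ketone; the one-carbon keto tether can reach only the alkene face cis to the acyl group, so the two cyclopropane CH centres and the quaternary apex are all dictated by the stereocentre of 1, and a copper catalyst is used because copper carbenoids have little tendency to insert into C–H bonds.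

Step 4
Reactants: 6 tert-butyl (5S)-8-oxotricyclo[3.2.1.0(2,7)]octane-1-carboxylate
Product: 7 (3S)-7-exo-(tert-butoxycarbonyl)bicyclo[4.1.0]heptane-3-carboxylic acid (carboxyl cis to the cyclopropane)
Conditions: LiOH·H2O (1.1 equiv), THF/H2O, 0 °C → rt; then 1 M HCl to pH 4, 0 °C
Reagents that add atoms: lithium hydroxide, [Li+].[OH-]
Why: Retro-Claisen (acid cleavage) of a non-enolisable β-keto ester: hydroxide adds to the strained one-carbon keto bridge and the bond to the ester-bearing cyclopropane carbon breaks, releasing an ester-stabilised cyclopropyl carbanion that is protonated in the position the bridge occupied (ester exo); the carboxylate left on ring A is cis to the cyclopropane by construction, does not epimerise as a carboxylate, and the tert-butyl ester resists hydroxide.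

Step 5
Reactants: 7 (3S)-7-exo-(tert-butoxycarbonyl)bicyclo[4.1.0]heptane-3-carboxylic acid
Product: 8 tert-butyl (3S)-3-(hydroxymethyl)bicyclo[4.1.0]heptane-7-exo-carboxylate (hydroxymethyl cis to the cyclopropane)
Conditions: BH3·SMe2, THF, 0 °C → rt; MeOH quench
Reagents that add atoms: none
Why: Chemoselective borane reduction: a free carboxylic acid is reduced through its acyloxyborane far faster than a tert-butyl ester, and no stereocentre is touched.

Step 6
Reactants: 8 tert-butyl (3S)-3-(hydroxymethyl)bicyclo[4.1.0]heptane-7-exo-carboxylate
Product: 9 tert-butyl (3S)-3-(tosyloxymethyl)bicyclo[4.1.0]heptane-7-exo-carboxylate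
Conditions: TsCl, Et3N, DMAP (cat.), CH2Cl2, 0 °C → rt
Reagents that add atoms: p-toluenesulfonyl chloride, Cc1ccc(cc1)S(Cl)(=O)=O
Why: Standard sulfonylation of an unhindered primary alcohol; the leaving group sits on a primary carbon one atom from the stereocentre, so no epimerisation or rearrangement is expected.

Step 7
Reactants: 10 2,2-dimethyl-1,3-dioxan-5-ol; 11 1,7-dibromoheptane
Product: 12 5-[(7-bromoheptyl)oxy]-2,2-dimethyl-1,3-dioxane
Conditions: 11 (4 equiv), 50% aq. NaOH, n-Bu4NHSO4 (cat.), 50 °C
Reagents that add atoms: none
Why: Williamson ether synthesis under phase-transfer conditions; the excess of dibromide suppresses double alkylation, the acetal is stable to base, and unreacted 11 is recovered by distillation.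

Step 8
Reactants: 9 tert-butyl (3S)-3-(tosyloxymethyl)bicyclo[4.1.0]heptane-7-exo-carboxylate; 12 5-[(7-bromoheptyl)oxy]-2,2-dimethyl-1,3-dioxane
Product: 14 tert-butyl (3S)-3-{8-[(2,2-dimethyl-1,3-dioxan-5-yl)oxy]octyl}bicyclo[4.1.0]heptane-7-exo-carboxylate (chain cis to the cyclopropane), via alkylmagnesium bromide 13 (not isolated)
Conditions: 12, Mg, THF, 40 °C; then 9, Li2CuCl4 (5 mol %), THF, −30 °C → rt
Reagents that add atoms: none
Why: Copper-catalysed sp3–sp3 cross-coupling of a primary tosylate with a primary alkylmagnesium bromide (Kochi-type coupling); at low temperature the hindered tert-butyl ester and the acetal are not attacked, and the bond is formed one carbon away from the stereocentre, which is therefore unchanged.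

Step 9
Reactants: 14 tert-butyl (3S)-3-{8-[(2,2-dimethyl-1,3-dioxan-5-yl)oxy]octyl}bicyclo[4.1.0]heptane-7-exo-carboxylate
Product: 16 N-tosylhydrazone (E) of (3S)-3-{8-[(2,2-dimethyl-1,3-dioxan-5-yl)oxy]octyl}bicyclo[4.1.0]heptane-7-exo-carbaldehyde, via aldehyde 15 (not isolated)
Conditions: i-Bu2AlH, CH2Cl2, −78 °C; MeOH, aq. potassium sodium tartrate; then TsNHNH2, MeOH, rt
Reagents that add atoms: p-toluenesulfonohydrazide, Cc1ccc(cc1)S(=O)(=O)NN
Why: Partial reduction of an ester by i-Bu2AlH stops at the aluminium hemiacetal at −78 °C, especially for a tert-butyl ester, and the aldehyde released on work-up is condensed at once with the hydrazide without acid, so the acetal is safe and the exo aldehyde is not handled long enough to degrade.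

Step 10
Reactants: 16 N-tosylhydrazone of (3S)-3-{8-[(2,2-dimethyl-1,3-dioxan-5-yl)oxy]octyl}bicyclo[4.1.0]heptane-7-exo-carbaldehyde
Product: 19 5-({8-[(3S)-cis-bicyclo[4.2.0]oct-7-en-3-yl]octyl}oxy)-2,2-dimethyl-1,3-dioxane (chain cis to the cyclobutene), via lithium tosylhydrazonide 17 (not isolated), via diazoalkane 18 (not isolated)
Conditions: LiN(SiMe3)2 (1.05 equiv), THF, −78 °C; hν (Hg lamp, Pyrex), −40 → 0 °C
Reagents that add atoms: none
Why: Photochemical aprotic Bamford–Stevens reaction: the salt gives the diazoalkane, this gives a cyclopropylcarbene, and a cyclopropane bond shifts to the carbene carbon to give the cyclobutene, which is the precedented expansion of 7-norcaranylcarbene to bicyclo[4.2.0]oct-7-ene; the migrating carbon keeps its configuration, so ring B stays cis to the chain, and the non-nucleophilic amide base avoids addition to the C=N bond.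

Step 11
Reactants: 19 5-({8-[(3S)-cis-bicyclo[4.2.0]oct-7-en-3-yl]octyl}oxy)-2,2-dimethyl-1,3-dioxane; 20 ethyl diazoacetate
Product: 21 ethyl (3S)-3-{8-[(2,2-dimethyl-1,3-dioxan-5-yl)oxy]octyl}tricyclo[4.3.0.0(7,9)]nonane-8-exo-carboxylate (ring A cis-fused to ring B; cyclopropane on the outer bond of ring B anti to ring A; chain cis to ring B)
Conditions: 20 (slow addition), Rh2(OAc)4 (1 mol %), CH2Cl2, rt
Reagents that add atoms: none
Why: Rhodium-carbenoid cyclopropanation of a strained cis-alkene, known for cyclobutenes; the carbenoid approaches the convex face of ring B, anti to ring A, which sets the two new ring-fusion centres, and the ester prefers the exo position away from the four-membered ring, while slow addition limits carbene dimerisation.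

Step 12
Reactants: 21 ethyl (3S)-3-{8-[(2,2-dimethyl-1,3-dioxan-5-yl)oxy]octyl}tricyclo[4.3.0.0(7,9)]nonane-8-exo-carboxylate
Product: 23 N-tosylhydrazone (E) of (3S)-3-{8-[(2,2-dimethyl-1,3-dioxan-5-yl)oxy]octyl}tricyclo[4.3.0.0(7,9)]nonane-8-exo-carbaldehyde (stereochemistry as in 21), via aldehyde 22 (not isolated)
Conditions: i-Bu2AlH, CH2Cl2, −78 °C; MeOH, aq. potassium sodium tartrate; then TsNHNH2, MeOH, 0 °C → rt
Reagents that add atoms: p-toluenesulfonohydrazide, Cc1ccc(cc1)S(=O)(=O)NN
Why: Same partial ester reduction and acid-free condensation as in step 9; the bicyclo[2.1.0]pentane aldehyde is trapped as the crystalline hydrazone without isolation, and no stereocentre is changed.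

Step 13
Reactants: 23 N-tosylhydrazone of (3S)-3-{8-[(2,2-dimethyl-1,3-dioxan-5-yl)oxy]octyl}tricyclo[4.3.0.0(7,9)]nonane-8-exo-carbaldehyde
Product: 26 5-({8-[(8S)-tricyclo[4.4.0.0(2,5)]dec-3-en-8-yl]octyl}oxy)-2,2-dimethyl-1,3-dioxane (rings A B C cis-anti-cis; ring C a cyclobutene; chain cis to ring B), via lithium tosylhydrazonide 24 (not isolated), via diazoalkane 25 (not isolated)
Conditions: LiN(SiMe3)2 (1.05 equiv), THF, −78 °C; hν (Hg lamp, Pyrex), 0.01 M, −40 → −10 °C
Reagents that add atoms: none
Why: Deprotonation gives the lithium tosylhydrazonide 24, which on irradiation loses lithium p-toluenesulfinate to give the diazoalkane 25, and photolysis of 25 expels N2 to leave a singlet cyclopropylcarbene. In its bisected conformation the empty carbene orbital overlaps with both cyclopropane bonds that run to ring B, and one of them shifts to the carbene carbon in a concerted 1,2-shift, so the three-membered ring grows into the cyclobutene ring C while the new bond from ring B to the former carbene carbon is formed. The closest known reaction is the aprotic Bamford–Stevens expansion of cyclopropylcarbenes to cyclobutenes, the reaction type of step 10, applied here to a bicyclo[2.1.0]pentane whose strain is of the same order as that of the bicyclo[2.2.0]hexene formed, so the energy of the carbene drives the shift and no large strain increase opposes it. Ring C is closed by ring enlargement through a 1,2-alkyl shift and not by cyclisation of an open chain. No stereocentre is created, because the two carbons that complete ring C become sp2, and the two ring B carbons keep their configuration because the shift is suprafacial with retention at the migrating carbon, which preserves the cis B/C fusion and the anti relation to ring A set in step 11. Regioselectivity is not an issue, since migration of either bond gives the same alkene. The step needs ring expansion to win over cycloreversion with loss of a two-carbon fragment, over hydrogen shift and over bimolecular reactions of 25; this is secured by the exo carbene centre, the absence of any migratable hydrogen other than the cyclopropyl methine, high dilution, continuous irradiation that keeps 25 at low concentration, and a temperature at which the strained σ bonds do not cleave.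

Step 14
Reactants: 26 5-({8-[(8S)-tricyclo[4.4.0.0(2,5)]dec-3-en-8-yl]octyl}oxy)-2,2-dimethyl-1,3-dioxane; 20 ethyl diazoacetate
Product: 27 ethyl ester of the exo cyclopropanecarboxylic acid fused to the former double bond of ring C of 26 (cyclopropane anti to ring B; rings A B C and chain as in 26)
Conditions: 20 (slow addition), Rh2(OAc)4 (1 mol %), CH2Cl2, 0 °C
Reagents that add atoms: none
Why: Rhodium-carbenoid cyclopropanation as in step 11; the folded bicyclo[2.2.0]hexene exposes only its exo face, so the two new ring-fusion centres are set anti to ring B, and the ester again prefers the exo position.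

Step 15
Reactants: 27 ethyl ester of the exo cyclopropanecarboxylic acid fused to ring C
Product: 29 N-tosylhydrazone (E) of the exo cyclopropanecarbaldehyde fused to ring C (stereochemistry as in 27), via aldehyde 28 (not isolated)
Conditions: i-Bu2AlH, CH2Cl2, −78 °C; MeOH, aq. potassium sodium tartrate; then TsNHNH2, MeOH, 0 °C
Reagents that add atoms: p-toluenesulfonohydrazide, Cc1ccc(cc1)S(=O)(=O)NN
Why: Same partial reduction and condensation as in steps 9 and 12, kept cold throughout because the substrate now contains a bicyclo[2.2.0]hexane and a bicyclo[2.1.0]pentane; no stereocentre is changed.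

Step 16
Reactants: 29 N-tosylhydrazone of the exo cyclopropanecarbaldehyde fused to ring C
Product: 32 5-({8-[(10S)-tetracyclo[6.4.0.0(2,7).0(3,6)]dodec-4-en-10-yl]octyl}oxy)-2,2-dimethyl-1,3-dioxane (rings A B C D cis-anti-cis-anti-cis; ring D a cyclobutene; chain cis to ring B), via lithium tosylhydrazonide 30 (not isolated), via diazoalkane 31 (not isolated)
Conditions: LiN(SiMe3)2 (1.05 equiv), THF, −78 °C; hν (Hg lamp, Pyrex), 0.01 M, −40 → −10 °C
Reagents that add atoms: none
Why: Second use of the photochemical Bamford–Stevens cyclopropylcarbene expansion of step 13; the migrating ring C carbon keeps its configuration, so the C/D fusion is cis and anti to ring B, and no new stereocentre arises because the ring D carbons formed are sp2.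

Step 17
Reactants: 32 5-({8-[(10S)-tetracyclo[6.4.0.0(2,7).0(3,6)]dodec-4-en-10-yl]octyl}oxy)-2,2-dimethyl-1,3-dioxane
Product: 33 5-({8-[(10S)-tetracyclo[6.4.0.0(2,7).0(3,6)]dodecan-10-yl]octyl}oxy)-2,2-dimethyl-1,3-dioxane
Conditions: 2-nitrobenzenesulfonohydrazide, Et3N, CH2Cl2, rt
Reagents that add atoms: none
Why: Diimide, released from the sulfonohydrazide under mild base, transfers two hydrogens in a concerted syn fashion to the strained cyclobutene, which is among the fastest diimide acceptors; no metal is present to hydrogenolyse the ladder σ bonds, and the new carbons are CH2 groups, so no stereocentre is formed.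

Step 18
Reactants: 33 5-({8-[(10S)-tetracyclo[6.4.0.0(2,7).0(3,6)]dodecan-10-yl]octyl}oxy)-2,2-dimethyl-1,3-dioxane
Product: 34 2-({8-[(10S)-tetracyclo[6.4.0.0(2,7).0(3,6)]dodecan-10-yl]octyl}oxy)propane-1,3-diol (all ring fusions cis; neighbouring rings anti; chain cis to ring B)
Conditions: 1 M HCl, THF, rt
Reagents that add atoms: none
Why: Acid-catalysed hydrolysis of an isopropylidene acetal of a 1,3-diol, which is more labile than a dioxolane; saturated cyclobutanes are inert to dilute aqueous acid at room temperature, so the ladder and all seven stereocentres are unaffected.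

## Compound list

1 | (S)-cyclohex-3-ene-1-carboxylic acid | OC(=O)[C@H]1CCC=CC1 | starting material
2 | mono-tert-butyl malonate (3-tert-butoxy-3-oxopropanoic acid) | CC(C)(C)OC(=O)CC(O)=O | starting material
3 | (S)-cyclohex-3-en-1-yl(1H-imidazol-1-yl)methanone | O=C([C@H]1CCC=CC1)n1ccnc1 | intermediate
4 | tert-butyl 3-[(1S)-cyclohex-3-en-1-yl]-3-oxopropanoate | CC(C)(C)OC(=O)CC(=O)[C@H]1CCC=CC1 | intermediate
5 | tert-butyl 2-diazo-3-[(1S)-cyclohex-3-en-1-yl]-3-oxopropanoate | CC(C)(C)OC(=O)C(=[N+]=[N-])C(=O)[C@H]1CCC=CC1 | intermediate
6 | tert-butyl (5S)-8-oxotricyclo[3.2.1.0(2,7)]octane-1-carboxylate | O=C1[C@H]2CC[C@@H]3[C@H](C2)[C@]13C(=O)OC(C)(C)C | intermediate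
7 | (3S)-7-exo-(tert-butoxycarbonyl)bicyclo[4.1.0]heptane-3-carboxylic acid, carboxyl cis to the cyclopropane | OC(=O)[C@H]1CC[C@@H]2[C@H](C1)[C@H]2C(=O)OC(C)(C)C | intermediate
8 | tert-butyl (3S)-3-(hydroxymethyl)bicyclo[4.1.0]heptane-7-exo-carboxylate, hydroxymethyl cis to the cyclopropane | OC[C@H]1CC[C@@H]2[C@H](C1)[C@H]2C(=O)OC(C)(C)C | intermediate
9 | tert-butyl (3S)-3-(tosyloxymethyl)bicyclo[4.1.0]heptane-7-exo-carboxylate | Cc1ccc(cc1)S(=O)(=O)OC[C@H]1CC[C@@H]2[C@H](C1)[C@H]2C(=O)OC(C)(C)C | intermediate
10 | 2,2-dimethyl-1,3-dioxan-5-ol | CC1(C)OCC(O)CO1 | starting material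
11 | 1,7-dibromoheptane | BrCCCCCCCBr | starting material
12 | 5-[(7-bromoheptyl)oxy]-2,2-dimethyl-1,3-dioxane | CC1(C)OCC(CO1)OCCCCCCCBr | intermediate
13 | {7-[(2,2-dimethyl-1,3-dioxan-5-yl)oxy]heptyl}magnesium bromide | CC1(C)OCC(CO1)OCCCCCCC[Mg]Br | intermediate
14 | tert-butyl (3S)-3-{8-[(2,2-dimethyl-1,3-dioxan-5-yl)oxy]octyl}bicyclo[4.1.0]heptane-7-exo-carboxylate, chain cis to the cyclopropane | CC1(C)OCC(CO1)OCCCCCCCC[C@H]1CC[C@@H]2[C@H](C1)[C@H]2C(=O)OC(C)(C)C | intermediate
15 | (3S)-3-{8-[(2,2-dimethyl-1,3-dioxan-5-yl)oxy]octyl}bicyclo[4.1.0]heptane-7-exo-carbaldehyde | CC1(C)OCC(CO1)OCCCCCCCC[C@H]1CC[C@@H]2[C@H](C1)[C@H]2C=O | intermediate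
16 | N-tosylhydrazone (E) of 15 | CC1(C)OCC(CO1)OCCCCCCCC[C@H]1CC[C@@H]2[C@H](C1)[C@H]2/C=N/NS(=O)(=O)c1ccc(C)cc1 | intermediate
17 | lithium salt of 16 | [Li+].CC1(C)OCC(CO1)OCCCCCCCC[C@H]1CC[C@@H]2[C@H](C1)[C@H]2/C=N/[N-]S(=O)(=O)c1ccc(C)cc1 | intermediate
18 | (3S)-7-exo-(diazomethyl)-3-{8-[(2,2-dimethyl-1,3-dioxan-5-yl)oxy]octyl}bicyclo[4.1.0]heptane | CC1(C)OCC(CO1)OCCCCCCCC[C@H]1CC[C@@H]2[C@H](C1)[C@H]2C=[N+]=[N-] | intermediate
19 | 5-({8-[(3S)-cis-bicyclo[4.2.0]oct-7-en-3-yl]octyl}oxy)-2,2-dimethyl-1,3-dioxane, chain cis to the cyclobutene | CC1(C)OCC(CO1)OCCCCCCCC[C@H]1CC[C@@H]2[C@H](C1)C=C2 | intermediate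
20 | ethyl diazoacetate | CCOC(=O)C=[N+]=[N-] | starting material
21 | ethyl (3S)-3-{8-[(2,2-dimethyl-1,3-dioxan-5-yl)oxy]octyl}tricyclo[4.3.0.0(7,9)]nonane-8-exo-carboxylate, cyclopropane anti to ring A, chain cis to ring B | CC1(C)OCC(CO1)OCCCCCCCC[C@H]1CC[C@@H]2[C@H](C1)[C@H]1[C@H](C(=O)OCC)[C@@H]21 | intermediate
22 | (3S)-3-{8-[(2,2-dimethyl-1,3-dioxan-5-yl)oxy]octyl}tricyclo[4.3.0.0(7,9)]nonane-8-exo-carbaldehyde | CC1(C)OCC(CO1)OCCCCCCCC[C@H]1CC[C@@H]2[C@H](C1)[C@H]1[C@H](C=O)[C@@H]21 | intermediate
23 | N-tosylhydrazone (E) of 22 | CC1(C)OCC(CO1)OCCCCCCCC[C@H]1CC[C@@H]2[C@H](C1)[C@H]1[C@H](/C=N/NS(=O)(=O)c3ccc(C)cc3)[C@@H]21 | intermediate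
24 | lithium salt of 23 | [Li+].CC1(C)OCC(CO1)OCCCCCCCC[C@H]1CC[C@@H]2[C@H](C1)[C@H]1[C@H](/C=N/[N-]S(=O)(=O)c3ccc(C)cc3)[C@@H]21 | intermediate
25 | 8-exo-diazomethyl analogue of 22 | CC1(C)OCC(CO1)OCCCCCCCC[C@H]1CC[C@@H]2[C@H](C1)[C@H]1[C@H](C=[N+]=[N-])[C@@H]21 | intermediate
26 | 5-({8-[(8S)-tricyclo[4.4.0.0(2,5)]dec-3-en-8-yl]octyl}oxy)-2,2-dimethyl-1,3-dioxane, rings A, B, C cis-anti-cis, chain cis to ring B | CC1(C)OCC(CO1)OCCCCCCCC[C@H]1CC[C@@H]2[C@H](C1)[C@H]1C=C[C@@H]21 | intermediate
27 | ethyl ester of the exo cyclopropanecarboxylic acid fused to ring C of 26, cyclopropane anti to ring B | CC1(C)OCC(CO1)OCCCCCCCC[C@H]1CC[C@@H]2[C@H](C1)[C@H]1[C@@H]3[C@@H](C(=O)OCC)[C@@H]3[C@@H]21 | intermediate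
28 | exo cyclopropanecarbaldehyde corresponding to 27 | CC1(C)OCC(CO1)OCCCCCCCC[C@H]1CC[C@@H]2[C@H](C1)[C@H]1[C@@H]3[C@@H](C=O)[C@@H]3[C@@H]21 | intermediate
29 | N-tosylhydrazone (E) of 28 | CC1(C)OCC(CO1)OCCCCCCCC[C@H]1CC[C@@H]2[C@H](C1)[C@H]1[C@@H]3[C@@H](/C=N/NS(=O)(=O)c4ccc(C)cc4)[C@@H]3[C@@H]21 | intermediate
30 | lithium salt of 29 | [Li+].CC1(C)OCC(CO1)OCCCCCCCC[C@H]1CC[C@@H]2[C@H](C1)[C@H]1[C@@H]3[C@@H](/C=N/[N-]S(=O)(=O)c4ccc(C)cc4)[C@@H]3[C@@H]21 | intermediate
31 | exo diazomethyl analogue of 28 | CC1(C)OCC(CO1)OCCCCCCCC[C@H]1CC[C@@H]2[C@H](C1)[C@H]1[C@@H]3[C@@H](C=[N+]=[N-])[C@@H]3[C@@H]21 | intermediate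
32 | 5-({8-[(10S)-tetracyclo[6.4.0.0(2,7).0(3,6)]dodec-4-en-10-yl]octyl}oxy)-2,2-dimethyl-1,3-dioxane, cis-anti-cis-anti-cis | CC1(C)OCC(CO1)OCCCCCCCC[C@H]1CC[C@@H]2[C@H](C1)[C@H]1[C@@H]3C=C[C@@H]3[C@@H]21 | intermediate
33 | 5-({8-[(10S)-tetracyclo[6.4.0.0(2,7).0(3,6)]dodecan-10-yl]octyl}oxy)-2,2-dimethyl-1,3-dioxane | CC1(C)OCC(CO1)OCCCCCCCC[C@H]1CC[C@@H]2[C@H](C1)[C@H]1[C@@H]3CC[C@@H]3[C@@H]21 | intermediate
34 | 2-({8-[(10S)-tetracyclo[6.4.0.0(2,7).0(3,6)]dodecan-10-yl]octyl}oxy)propane-1,3-diol | OCC(CO)OCCCCCCCC[C@H]1CC[C@@H]2[C@H](C1)[C@H]1[C@@H]3CC[C@@H]3[C@@H]21 | target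

## Step count and least certain steps

Total: 18 steps. Longest linear sequence: 17 steps (steps 1 to 6 and 8 to 18, from 1 to 34); step 7 supplies fragment 12 in one step.

**Step 13 (key step).**
- Most likely failure: the carbene partitions toward cycloreversion, with loss of a two-carbon fragment that restores the ring B double bond, or toward a 1,2-hydrogen shift. The diazo intermediate may also be consumed by cycloaddition to the strained alkene as it accumulates. The cause is that the rearrangement must pass through a more strained transition state than in the norcarane case of step 10.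
- Fallback, from 19 back to 26: acetophenone-sensitised [2+2] photocycloaddition of 19 with maleic anhydride on the exo face of ring B should give the ring C cyclobutane-1,2-dicarboxylic anhydride F1. Mild aqueous hydrolysis (NaHCO3, then careful acidification) gives the cis-dicarboxylic acid F2. Oxidative bis-decarboxylation with Pb(OAc)4 in pyridine introduces the ring C double bond and returns to the route at 26. The two carboxyl-bearing centres become sp2, so only the facial selectivity toward ring B matters.

**Step 16.**
- Most likely failure: the same partitioning of the carbene, made worse by the additional bicyclo[2.2.0]hexane, whose central bond may also open thermally during work-up.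
- Fallback, from 26 back to 32: the same sensitised [2+2] photocycloaddition of maleic anhydride to the ring C double bond, anti to ring B, gives the ring D anhydride F3. Hydrolysis gives the cis-dicarboxylic acid F4. Bis-decarboxylation with Pb(OAc)4 in pyridine rejoins the route at 32.

**Step 4.**
- Most likely failure: hydroxide attacks a cyclopropane carbon of the doubly activated ring (homoconjugate opening) instead of the ketone, or cleavage is slow enough for ester hydrolysis to interfere.
- Fallback, from 1 back to 16 (it also bypasses step 3), using a lactone tether. This is judged less reliable in the ring-forming step, because a seven-membered lactone must close in competition with C–H insertion, but it never places the stereocentre next to a carbonyl.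
  - LiAlH4 reduction of 1 gives (S)-cyclohex-3-en-1-ylmethanol F5.
  - Acylation with glyoxylic acid chloride p-toluenesulfonylhydrazone (PhNMe2, then Et3N) gives the diazoacetate F6.
  - Cu(MeCN)4PF6-catalysed intramolecular cyclopropanation at high dilution gives the bridged seven-membered lactone F7, with the cyclopropane necessarily cis to the tether.
  - NaOMe in MeOH at reflux opens the lactone and epimerises the ester to the exo hydroxy methyl ester F8.
  - Tosylation gives the tosylate F9, and coupling with 13 (Li2CuCl4) gives the methyl ester F10.
  - F10 under the conditions of step 9 gives 16.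

**Step 12.**
- Most likely failure: over-reduction beyond the aldehyde oxidation level, or opening of the bicyclo[2.1.0]pentane promoted by the Lewis-acidic aluminium reagent; the same concern applies to step 15.
- Fallback, from 21 back to 22: full reduction with LiAlH4 in Et2O at 0 °C gives the exo cyclopropylmethanol F11. Buffered Dess–Martin oxidation (NaHCO3, CH2Cl2, 0 °C) gives aldehyde 22, which is condensed with the hydrazide as in step 12.

## Further compounds

F1 | step 13 | cyclobutane-1,2-dicarboxylic anhydride fused to the outer bond of ring B of 19, anti to ring A | CC1(C)OCC(CO1)OCCCCCCCC[C@H]1CC[C@@H]2[C@H](C1)[C@H]1[C@@H]3C(=O)OC(=O)[C@@H]3[C@@H]21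
F2 | step 13 | cis-dicarboxylic acid from F1 | CC1(C)OCC(CO1)OCCCCCCCC[C@H]1CC[C@@H]2[C@H](C1)[C@H]1[C@H](C(=O)O)[C@H](C(=O)O)[C@@H]21
F3 | step 16 | cyclobutane-1,2-dicarboxylic anhydride fused to the outer bond of ring C of 26, anti to ring B | CC1(C)OCC(CO1)OCCCCCCCC[C@H]1CC[C@@H]2[C@H](C1)[C@H]1[C@@H]3[C@H]4C(=O)OC(=O)[C@H]4[C@@H]3[C@@H]21
F4 | step 16 | cis-dicarboxylic acid from F3 | CC1(C)OCC(CO1)OCCCCCCCC[C@H]1CC[C@@H]2[C@H](C1)[C@H]1[C@@H]3[C@@H](C(=O)O)[C@@H](C(=O)O)[C@@H]3[C@@H]21
F5 | step 4 | (S)-cyclohex-3-en-1-ylmethanol | OC[C@H]1CCC=CC1
F6 | step 4 | [(1S)-cyclohex-3-en-1-yl]methyl diazoacetate | [N-]=[N+]=CC(=O)OC[C@H]1CCC=CC1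
F7 | step 4 | bridged seven-membered lactone joining the hydroxymethyl carbon to the endo position of the cyclopropane apex | O=C1OC[C@H]2CC[C@@H]3[C@H](C2)[C@H]13
F8 | step 4 | methyl (3S)-3-(hydroxymethyl)bicyclo[4.1.0]heptane-7-exo-carboxylate | OC[C@H]1CC[C@@H]2[C@H](C1)[C@H]2C(=O)OC
F9 | step 4 | methyl (3S)-3-(tosyloxymethyl)bicyclo[4.1.0]heptane-7-exo-carboxylate | Cc1ccc(cc1)S(=O)(=O)OC[C@H]1CC[C@@H]2[C@H](C1)[C@H]2C(=O)OC
F10 | step 4 | methyl (3S)-3-{8-[(2,2-dimethyl-1,3-dioxan-5-yl)oxy]octyl}bicyclo[4.1.0]heptane-7-exo-carboxylate | CC1(C)OCC(CO1)OCCCCCCCC[C@H]1CC[C@@H]2[C@H](C1)[C@H]2C(=O)OC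
F11 | step 12 | exo cyclopropylmethanol from 21 | CC1(C)OCC(CO1)OCCCCCCCC[C@H]1CC[C@@H]2[C@H](C1)[C@H]1[C@H](CO)[C@@H]21
A1 | alternative 1 | cis-1,2-dihydrophthalic anhydride (meso) | O=C1OC(=O)[C@@H]2[C@H]1C=CC=C2
A2 | alternative 1 | exo-bicyclo[2.2.0]hex-5-ene-2,3-dicarboxylic anhydride (meso) | O=C1OC(=O)[C@@H]2[C@H]1[C@H]3C=C[C@@H]23
A3 | alternative 2 | anti-tricyclo[4.2.0.0(2,5)]octa-3,7-diene | C1=C[C@@H]2[C@H]1[C@H]1C=C[C@@H]21
A4 | alternative 2 | buta-1,3-diene | C=CC=C
A5 | alternative 2 | meso tetracyclic diene with ring A and ring D double bonds | C1=CC[C@@H]2[C@H](C1)[C@H]1[C@@H]3C=C[C@@H]3[C@@H]21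
A6 | alternative 3 | cis-bicyclo[4.2.0]octa-3,7-diene (meso) | C1=C[C@@H]2CC=CC[C@H]12
A7 | alternative 3 | cyclobutene | C1=CCC1
A8 | alternative 3 | meso tetracyclic [3]-ladderane with a ring A double bond | C1=CC[C@@H]2[C@H](C1)[C@H]1[C@@H]3CC[C@@H]3[C@@H]21
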